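The plan rests on disconnecting ring B of the tridepside across C2–C3 and C1–C6. Ring B atoms C3–C6, with the acylated O4 and the C6 methyl, are the diene carbons of 4-hydroxy-6-methyl-2-pyrone; C1 (carrying the ester to ring C) and C2 (carrying the hydroxyl) are the two carbons of a propiolate. The two ester links of the depside are thus in place before ring B exists, and one thermal pyrone–alkyne cycloaddition with loss of CO2 then builds ring B between them, with a pinacolboryl group on C2 as a latent hydroxyl. The precursors are the pyran-4-yl ester 7 of the protected ring A acid and the 3-borylpropiolate 17 of the protected ring C phenol.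

Key step: step 11

Remark: in each orsellinate ring, C1 carries the carbonyl carbon, C2 the ortho oxygen, C4 the para oxygen and C6 the methyl. Compounds 1, 5, 8 and 13 are taken as commercially available. Ring A is drawn from methyl orsellinate so that its substitution pattern is fixed from the start. The ring C phenol carries a benzyl ether on O2, which requires a temporary allyl group on O4. The target has no stereocentre; the bridged intermediate 18 forms as a racemate.

Step 1
Reactants: 1 methyl 2,4-dihydroxy-6-methylbenzoate (methyl orsellinate)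
Product: 2 methyl 4-(benzyloxy)-2-hydroxy-6-methylbenzoate
Conditions: BnBr (1.05 equiv), K2CO3 (1.2 equiv), acetone, reflux
Reagents that add atoms: benzyl bromide, BrCc1ccccc1
Why: Williamson etherification with one equivalent of halide should alkylate only the 4-OH, because the 2-OH is held in a hydrogen bond to the ester carbonyl and is far less nucleophilic.

Step 2
Reactants: 2 methyl 4-(benzyloxy)-2-hydroxy-6-methylbenzoate
Product: 3 methyl 4-(benzyloxy)-2-methoxy-6-methylbenzoate
Conditions: MeI (3 equiv), K2CO3 (2 equiv), DMF, 50 °C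
Reagents that add atoms: iodomethane, CI
Why: Williamson methylation of the remaining chelated phenol needs these more forcing dipolar aprotic conditions, under which the benzyl ether and the methyl ester are inert.

Step 3
Reactants: 3 methyl 4-(benzyloxy)-2-methoxy-6-methylbenzoate
Product: 4 4-(benzyloxy)-2-methoxy-6-methylbenzoic acid
Conditions: KOH (5 equiv), DMSO/H2O, 90 °C; then aq. HCl, 0 °C
Reagents that add atoms: potassium hydroxide, [K+].[OH-]
Why: Saponification of the di-ortho-substituted methyl ester requires hot hydroxide in aqueous DMSO, the ethers are stable to base, and cold acidification avoids decarboxylation of the electron-rich acid.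

Step 4
Reactants: 4 4-(benzyloxy)-2-methoxy-6-methylbenzoic acid; 5 4-hydroxy-6-methyl-2H-pyran-2-one
Product: 7 6-methyl-2-oxo-2H-pyran-4-yl 4-(benzyloxy)-2-methoxy-6-methylbenzoate, via acid chloride 6 (not isolated)
Conditions: (COCl)2 (1.5 equiv), DMF (cat.), CH2Cl2, 0 °C to rt, evaporate; then 5, Et3N (1.5 equiv), CH2Cl2, 0 °C to rt
Reagents that add atoms: none
Why: Acid chloride formation under Vilsmeier-type catalysis, then O-acylation of the acidic pyrone enol with Et3N and no nucleophilic acyl-transfer catalyst, should give the enol ester and avoid O-to-C acyl migration to C3 of the pyrone.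

Step 5
Reactants: 8 2,4-dihydroxy-6-methylbenzoic acid (orsellinic acid)
Product: 9 benzyl 2,4-dihydroxy-6-methylbenzoate
Conditions: BnBr (1.05 equiv), KHCO3 (1.2 equiv), DMF, rt
Reagents that add atoms: benzyl bromide, BrCc1ccccc1
Why: SN2 alkylation of the carboxylate; KHCO3 deprotonates only the carboxylic acid, so both phenols stay free, and room temperature avoids decarboxylation of 8.

Step 6
Reactants: 9 benzyl 2,4-dihydroxy-6-methylbenzoate
Product: 10 benzyl 4-(allyloxy)-2-hydroxy-6-methylbenzoate
Conditions: allyl bromide (1.05 equiv), K2CO3 (1.2 equiv), acetone, rt to 50 °C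
Reagents that add atoms: allyl bromide, C=CCBr
Why: Williamson etherification that again discriminates the free 4-OH from the chelated 2-OH and places a temporary allyl group on O4.

Step 7
Reactants: 10 benzyl 4-(allyloxy)-2-hydroxy-6-methylbenzoate
Product: 11 benzyl 4-(allyloxy)-2-(benzyloxy)-6-methylbenzoate
Conditions: BnBr (1.5 equiv), K2CO3 (2 equiv), DMF, 60 °C
Reagents that add atoms: benzyl bromide, BrCc1ccccc1
Why: Williamson benzylation of the chelated 2-OH, now the only acidic site, under forcing conditions.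

Step 8
Reactants: 11 benzyl 4-(allyloxy)-2-(benzyloxy)-6-methylbenzoate
Product: 12 benzyl 2-(benzyloxy)-4-hydroxy-6-methylbenzoate
Conditions: Pd(PPh3)4 (3 mol%), morpholine (5 equiv), THF, rt
Reagents that add atoms: none
Why: Tsuji–Trost deallylation in which zerovalent palladium ionises the allyl aryl ether and morpholine captures the allyl unit, leaving the benzyl ether and benzyl ester untouched.

Step 9
Reactants: 12 benzyl 2-(benzyloxy)-4-hydroxy-6-methylbenzoate; 13 propiolic acid
Product: 14 benzyl 2-(benzyloxy)-6-methyl-4-(prop-2-ynoyloxy)benzoate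
Conditions: DCC (1.2 equiv), DMAP (5 mol%), CH2Cl2, –20 to 0 °C
Reagents that add atoms: none
Why: Steglich-type carbodiimide esterification of the only free hydroxyl, run cold with a trace of DMAP to limit conjugate addition to the ynoate.

Step 10
Reactants: 14 benzyl 2-(benzyloxy)-6-methyl-4-(prop-2-ynoyloxy)benzoate
Product: 17 benzyl 2-(benzyloxy)-6-methyl-4-{[3-(4,4,5,5-tetramethyl-1,3,2-dioxaborolan-2-yl)prop-2-ynoyl]oxy}benzoate, via lithium acetylide 15 (not isolated), via lithium alkynylborate 16 (not isolated)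
Conditions: iPrOBpin (1.2 equiv), THF, –78 °C, LiN(SiMe3)2 (1.05 equiv) added dropwise; then HCl in Et2O (1.1 equiv), –78 °C to rt; filter, concentrate, use crude
Reagents that add atoms: 2-isopropoxy-4,4,5,5-tetramethyl-1,3,2-dioxaborolane, CC(C)OB1OC(C)(C)C(C)(C)O1
Why: The hindered amide removes the acidic ynoate C–H at –78 °C (aryl esters tolerate lithium amides at this temperature, as in aryl ester enolate chemistry), acetylide 15 is captured at once by the borate to give ate complex 16, and anhydrous HCl expels isopropanol, which is the standard alkynyllithium–borate route to 1-alkynylboronic esters.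

Step 11
Reactants: 7 6-methyl-2-oxo-2H-pyran-4-yl 4-(benzyloxy)-2-methoxy-6-methylbenzoate; 17 benzyl 2-(benzyloxy)-6-methyl-4-{[3-(4,4,5,5-tetramethyl-1,3,2-dioxaborolan-2-yl)prop-2-ynoyl]oxy}benzoate
Product: 19 benzyl 2-(benzyloxy)-4-{[4-{[4-(benzyloxy)-2-methoxy-6-methylbenzoyl]oxy}-6-methyl-2-(4,4,5,5-tetramethyl-1,3,2-dioxaborolan-2-yl)benzoyl]oxy}-6-methylbenzoate, via bridged bicyclic lactone 18 (not isolated)
Conditions: 17 (1.3 equiv), 1,2-dichlorobenzene, 160 °C, sealed tube, Ar
Reagents that add atoms: none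
Why: Pyrone 7 serves as an ambiphilic cyclic diene, and alkyne 17 adds across its C3 and C6 in a thermal concerted [4+2] cycloaddition to give bridged lactone 18, which loses CO2 by retro-[4+2] and so aromatises. The closest known reaction type is the Diels–Alder/decarboxylation cascade of 2-pyrones with alkynylboronic esters that gives arylboronic esters. Ring B is closed by an intermolecular [4+2] annulation that forms C2–C3 and C1–C6, followed by extrusion of the lactone bridge; no stereocentre is created in the product, since both bridgeheads of racemic 18 end as arene carbons. The step needs one regiochemical outcome: pyrone C3, the nucleophilic β-carbon of the 4-acyloxy enol unit, has to bond to the boron-bearing alkyne carbon, which is the electrophilic β-carbon of the ynoate, so that C6 with its methyl bonds to the ester-bearing carbon. This polarity match is supported sterically, because the bulky Bpin group then lies next to C3–H and not next to the C6 methyl. The neutral aprotic medium should leave the enol ester of 7, the benzyl groups and the C–B bond intact.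

Step 12
Reactants: 19 benzyl 2-(benzyloxy)-4-{[4-{[4-(benzyloxy)-2-methoxy-6-methylbenzoyl]oxy}-6-methyl-2-(4,4,5,5-tetramethyl-1,3,2-dioxaborolan-2-yl)benzoyl]oxy}-6-methylbenzoate
Product: 21 benzyl 2-(benzyloxy)-4-{[4-{[4-(benzyloxy)-2-methoxy-6-methylbenzoyl]oxy}-2-hydroxy-6-methylbenzoyl]oxy}-6-methylbenzoate (tribenzyl umbilicarate), via aryl borate ester 20 (not isolated)
Conditions: Me3NO (anhydrous, 1.5 equiv), CH2Cl2, 0 °C to rt; then aq. NH4Cl
Reagents that add atoms: trimethylamine N-oxide, C[N+](C)(C)[O-]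
Why: Amine N-oxide oxidation of the C–B bond: the oxide oxygen adds to boron, the aryl group migrates from boron to oxygen with loss of Me3N to give borate 20, and mild aqueous work-up hydrolyses the B–O bond, all without the basic peroxide that would cleave the depside esters.

Step 13
Reactants: 21 benzyl 2-(benzyloxy)-4-{[4-{[4-(benzyloxy)-2-methoxy-6-methylbenzoyl]oxy}-2-hydroxy-6-methylbenzoyl]oxy}-6-methylbenzoate
Product: 22 umbilicaric acid, 2-hydroxy-4-{[2-hydroxy-4-{[4-hydroxy-2-methoxy-6-methylbenzoyl]oxy}-6-methylbenzoyl]oxy}-6-methylbenzoic acid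
Conditions: H2 (1 atm), 10% Pd/C, EtOAc, rt
Reagents that add atoms: none
Why: Catalytic hydrogenolysis cleaves the two benzyl ethers and the benzyl ester in one operation, while the aryl ester links, the methyl ether and the arenes are inert under these conditions.

Compound list

1 | methyl 2,4-dihydroxy-6-methylbenzoate (methyl orsellinate) | COC(=O)c1c(C)cc(O)cc1O | starting material
2 | methyl 4-(benzyloxy)-2-hydroxy-6-methylbenzoate | COC(=O)c1c(C)cc(OCc2ccccc2)cc1O | intermediate
3 | methyl 4-(benzyloxy)-2-methoxy-6-methylbenzoate | COC(=O)c1c(C)cc(OCc2ccccc2)cc1OC | intermediate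
4 | 4-(benzyloxy)-2-methoxy-6-methylbenzoic acid | COc1cc(OCc2ccccc2)cc(C)c1C(=O)O | intermediate
5 | 4-hydroxy-6-methyl-2H-pyran-2-one | CC1=CC(O)=CC(=O)O1 | starting material
6 | 4-(benzyloxy)-2-methoxy-6-methylbenzoyl chloride | COc1cc(OCc2ccccc2)cc(C)c1C(=O)Cl | intermediate
7 | 6-methyl-2-oxo-2H-pyran-4-yl 4-(benzyloxy)-2-methoxy-6-methylbenzoate | COc1cc(OCc2ccccc2)cc(C)c1C(=O)OC1=CC(=O)OC(C)=C1 | intermediate
8 | 2,4-dihydroxy-6-methylbenzoic acid (orsellinic acid) | Cc1cc(O)cc(O)c1C(=O)O | starting material
9 | benzyl 2,4-dihydroxy-6-methylbenzoate | Cc1cc(O)cc(O)c1C(=O)OCc1ccccc1 | intermediate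
10 | benzyl 4-(allyloxy)-2-hydroxy-6-methylbenzoate | C=CCOc1cc(C)c(C(=O)OCc2ccccc2)c(O)c1 | intermediate
11 | benzyl 4-(allyloxy)-2-(benzyloxy)-6-methylbenzoate | C=CCOc1cc(C)c(C(=O)OCc2ccccc2)c(OCc2ccccc2)c1 | intermediate
12 | benzyl 2-(benzyloxy)-4-hydroxy-6-methylbenzoate | Oc1cc(C)c(C(=O)OCc2ccccc2)c(OCc2ccccc2)c1 | intermediate
13 | propiolic acid | C#CC(=O)O | starting material
14 | benzyl 2-(benzyloxy)-6-methyl-4-(prop-2-ynoyloxy)benzoate | C#CC(=O)Oc1cc(C)c(C(=O)OCc2ccccc2)c(OCc2ccccc2)c1 | intermediate
15 | lithium acetylide of 14, benzyl 2-(benzyloxy)-4-[(3-lithioprop-2-ynoyl)oxy]-6-methylbenzoate | [Li]C#CC(=O)Oc1cc(C)c(C(=O)OCc2ccccc2)c(OCc2ccccc2)c1 | intermediate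
16 | lithium isopropoxy(alkynyl)pinacolborate derived from 15 | [Li+].CC(C)O[B-]1(C#CC(=O)Oc2cc(C)c(C(=O)OCc3ccccc3)c(OCc3ccccc3)c2)OC(C)(C)C(C)(C)O1 | intermediate
17 | benzyl 2-(benzyloxy)-6-methyl-4-{[3-(4,4,5,5-tetramethyl-1,3,2-dioxaborolan-2-yl)prop-2-ynoyl]oxy}benzoate | CC1(C)OB(C#CC(=O)Oc2cc(C)c(C(=O)OCc3ccccc3)c(OCc3ccccc3)c2)OC1(C)C | intermediate
18 | racemic cycloadduct, 1-methyl-3-oxo-2-oxabicyclo[2.2.2]octa-5,7-diene with the ring A acyloxy group on C5, the ring C aryl ester on C7 and Bpin on C8 | O=C1OC2(C)C=C(OC(=O)c3c(OC)cc(OCc4ccccc4)cc3C)C1C(B3OC(C)(C)C(C)(C)O3)=C2C(=O)Oc1cc(C)c(C(=O)OCc2ccccc2)c(OCc2ccccc2)c1 | intermediate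
19 | benzyl 2-(benzyloxy)-4-{[4-{[4-(benzyloxy)-2-methoxy-6-methylbenzoyl]oxy}-6-methyl-2-(4,4,5,5-tetramethyl-1,3,2-dioxaborolan-2-yl)benzoyl]oxy}-6-methylbenzoate | COc1cc(OCc2ccccc2)cc(C)c1C(=O)Oc1cc(C)c(C(=O)Oc2cc(C)c(C(=O)OCc3ccccc3)c(OCc3ccccc3)c2)c(B2OC(C)(C)C(C)(C)O2)c1 | intermediate
20 | aryl pinacol borate of 21 (ring B O2 bonded to Bpin) | COc1cc(OCc2ccccc2)cc(C)c1C(=O)Oc1cc(C)c(C(=O)Oc2cc(C)c(C(=O)OCc3ccccc3)c(OCc3ccccc3)c2)c(OB2OC(C)(C)C(C)(C)O2)c1 | intermediate
21 | benzyl 2-(benzyloxy)-4-{[4-{[4-(benzyloxy)-2-methoxy-6-methylbenzoyl]oxy}-2-hydroxy-6-methylbenzoyl]oxy}-6-methylbenzoate (tribenzyl umbilicarate) | COc1cc(OCc2ccccc2)cc(C)c1C(=O)Oc1cc(C)c(C(=O)Oc2cc(C)c(C(=O)OCc3ccccc3)c(OCc3ccccc3)c2)c(O)c1 | intermediate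
22 | umbilicaric acid | COc1cc(O)cc(C)c1C(=O)Oc1cc(C)c(C(=O)Oc2cc(C)c(C(=O)O)c(O)c2)c(O)c1 | target

Total step count: 13 steps (steps 1–4 to pyrone ester 7; steps 5–10 to alkynylboronate 17; steps 11–13 to the target).
Longest linear sequence: 9 steps (8 → 9 → 10 → 11 → 12 → 14 → 17 → 19 → 22, steps 5–13).

Steps most likely to fail

Step 11. The cycloaddition may proceed in the reversed orientation, with boron ending next to the methyl-bearing carbon. It may also be so slow with the acyloxy-deactivated diene that thermal loss of the alkynylboronate or acyl transfer from the enol ester of 7 takes over. The fallback is a classical depside assembly without cycloaddition; it sets out from acid chloride 6 and phenol 12 and comes back at 21. Acid chloride 6 would acylate commercial 2,4-dihydroxy-6-methylbenzaldehyde (Et3N, CH2Cl2, 0 °C) at its non-chelated 4-OH to give 4-formyl-3-hydroxy-5-methylphenyl 4-(benzyloxy)-2-methoxy-6-methylbenzoate F1. Pinnick oxidation (NaClO2, NaH2PO4, 2-methyl-2-butene, tBuOH/THF/H2O) would give 4-{[4-(benzyloxy)-2-methoxy-6-methylbenzoyl]oxy}-2-hydroxy-6-methylbenzoic acid F2. Condensation of F2 with phenol 12 by trifluoroacetic anhydride in toluene at rt, the established way to join hindered o-hydroxy acids to phenols, should give 21, after which only step 13 remains.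

Step 10. The base or the acetylide may attack the aryl ester, or the electron-poor alkynylboronate may lose boron by protonolysis during acid release and handling. The fallback brings boron in after ring formation; it sets out from 14 and comes back at 19. Silver-catalysed bromination of the terminal alkyne (N-bromosuccinimide, AgNO3 cat., acetone, rt) would give benzyl 2-(benzyloxy)-4-[(3-bromoprop-2-ynoyl)oxy]-6-methylbenzoate F3. Heating F3 with pyrone 7 in 1,2-dichlorobenzene should give, by way of the bromo-substituted bridged lactone F4 and loss of CO2, the ring B aryl bromide F5, in the same orientation because the ester again polarises the alkyne. Miyaura borylation (B2pin2, Pd(dppf)Cl2, KOAc, dioxane, 80 °C) would convert F5 into 19.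

Step 9. The phenol or DMAP may add in conjugate fashion to the activated ynoate, and propiolic acid may oligomerise under the coupling conditions. The fallback masks the alkyne terminus; it sets out from 12 and comes back at 14. Phenol 12 would be esterified with commercial 3-(trimethylsilyl)propiolic acid (DCC, CH2Cl2, 0 °C) to give benzyl 2-(benzyloxy)-6-methyl-4-{[3-(trimethylsilyl)prop-2-ynoyl]oxy}benzoate F6. Protodesilylation with Bu4NF buffered by AcOH in THF at –78 °C should then give 14 without touching the aryl ester.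

Further compounds

F1 | step 11 | 4-formyl-3-hydroxy-5-methylphenyl 4-(benzyloxy)-2-methoxy-6-methylbenzoate | COc1cc(OCc2ccccc2)cc(C)c1C(=O)Oc1cc(C)c(C=O)c(O)c1
F2 | step 11 | 4-{[4-(benzyloxy)-2-methoxy-6-methylbenzoyl]oxy}-2-hydroxy-6-methylbenzoic acid | COc1cc(OCc2ccccc2)cc(C)c1C(=O)Oc1cc(C)c(C(=O)O)c(O)c1
F3 | step 10 | benzyl 2-(benzyloxy)-4-[(3-bromoprop-2-ynoyl)oxy]-6-methylbenzoate | BrC#CC(=O)Oc1cc(C)c(C(=O)OCc2ccccc2)c(OCc2ccccc2)c1
F4 | step 10 | racemic bromo cycloadduct, analogue of 18 with Br on C8 in place of Bpin | O=C1OC2(C)C=C(OC(=O)c3c(OC)cc(OCc4ccccc4)cc3C)C1C(Br)=C2C(=O)Oc1cc(C)c(C(=O)OCc2ccccc2)c(OCc2ccccc2)c1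
F5 | step 10 | benzyl 2-(benzyloxy)-4-{[4-{[4-(benzyloxy)-2-methoxy-6-methylbenzoyl]oxy}-2-bromo-6-methylbenzoyl]oxy}-6-methylbenzoate | COc1cc(OCc2ccccc2)cc(C)c1C(=O)Oc1cc(C)c(C(=O)Oc2cc(C)c(C(=O)OCc3ccccc3)c(OCc3ccccc3)c2)c(Br)c1
F6 | step 9 | benzyl 2-(benzyloxy)-6-methyl-4-{[3-(trimethylsilyl)prop-2-ynoyl]oxy}benzoate | C[Si](C)(C)C#CC(=O)Oc1cc(C)c(C(=O)OCc2ccccc2)c(OCc2ccccc2)c1
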